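Daucane numbering (defined in the first section) is used for atoms throughout. Bold arabic numbers refer to the compounds of the route.

## Analysis of the target

The target is a daucane (carotane) sesquiterpenoid ester. It is a trans-fused bicyclo[5.3.0]decane in which a cyclopentane (ring A: C1, C2, C3, C4, C5) shares the C1–C5 bond with a cycloheptane (ring B: C1, C5, C6, C7, C8, C9, C10); C1 is the quaternary fusion carbon with the C15 methyl group, C4 the tertiary carbinol carbon with the isopropyl group (C11 to C13), C5 the fusion CH, C6 the CH with the 4-hydroxybenzoate, C8 the carbon of the exocyclic methylene C14, and C9 the allylic carbinol carbon. The five stereocentres are 1R, 4R, 5S, 6S and 9R: with the C15 methyl group drawn β, H5 and the C6 acyloxy group are α, and the hydroxyl groups at C4 and C9 are β. C4, C5, C6 and C1 form one crowded cluster around C5, which is flanked by two fully substituted carbons, whereas C9 relates to the rest only through its 1,3-relationship to C1 across C10. The sensitive groups are the 2-methylene allylic alcohol (ionisation, transposition, migration of the alkene into the ring), the tertiary alcohol (dehydration, acyl migration from O6), the ester and the free phenol. The hard parts are the seven-membered ring, the all-carbon quaternary centre at the fusion, the trans fusion, and telling three hydroxyl groups apart so that only O6 is acylated. The feature that invites an unusual cut is the pattern of ring B: two functionalised pairs, C5/C6 and C8/C9 (with C14 on C8), are separated by the bare methylene C7 and are joined on the other side by the sp3–sp3 bond C1–C10 that ends at the quaternary carbon. This is the pattern of a cyclohepta-1,4-diene (C5=C6, C8=C9) formed from a cis-divinylcyclopropane, so ring B, C1 and every handle of ring B can come from one cyclopropanation/Cope event that makes and then breaks a C6–C8 bond absent from the target.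

## Retrosynthetic reasoning

**Phenol and C9 (20 ⇒ 19 ⇒ 18).**
- The last bonds made are the phenolic O–H (silyl ether cleavage) and C9–H.
- Cutting C9–H turns the fragile allylic alcohol into the α-methylene ketone **18**. It also postpones the third hydroxyl group until after the acylation, so O6 never competes with O9.
- The forward reduction must be 1,2-selective and must deliver hydride to the α face. The control element is the C15 methyl group, which sits on the β face 1,3 to C9.

**Ester bond (18 ⇒ 14 + 17).**
- The acyl–O6 bond is cut here because in **14** the only other hydroxyl group is the tertiary, isopropyl-flanked O4.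
- The acid **17** is the silyl-protected form of **15**.

**Oxidation level of C14 (14 ⇒ 13 ⇒ 12).**
- No C–C bond is cut.
- The unit C14=C8–C9=O is the reduced and hydrolysed form of the β-silyloxy enoate of **12**: ester to allylic alcohol **13**, then loss of the hydroxyl group with push from the enol ether.
- The gain is that C8, C9 and C14 are seen as a masked β-keto ester, which is the substitution that a siloxyvinyl diazoacetate brings along.

**C4–C11 (12 ⇒ 11).**
- The isopropyl group is removed to leave the cyclopentanone **11**.
- It is cut here, and not carried from the start, for two reasons. C4 can then be achiral in the key step, and in trans-fused **11** the β face of the carbonyl group is blocked by the C6 branch on neighbouring C5 and by the C15 methyl group.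
- An isopropyl nucleophile therefore has to come from the α face, which gives the 4β-hydroxyl group.

**C5–H and C6–O (11 ⇒ 10 ⇒ 8).**
- After re-masking of the ketone as its ketal (**10**), H5 and O6, both α, are removed together to give the trisubstituted alkene C5=C6 of **8**.
- Forward, one syn hydroboration–oxidation sets the trans fusion and the carbinol centre at once.
- The ketal looks the same from both faces, so the pseudoaxial C15 methyl group alone decides the face.

**Key disconnection, C1–C10 and C7–C8 (8 ⇒ 7 ⇒ 3 + 6).**
- Diene **8** is the [3,3] product of cis-divinylcyclopropane **7**: the retro-Cope step opens C1–C10 and closes the temporary bond C6–C8.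
- **7** falls apart at C7–C8 and C6–C8 into the achiral C10 diene **3** and the C5 diazo ester **6**.
- The two fragments are joined at the most hindered carbon of the target. The seven-membered ring, the quaternary centre and all handles of ring B appear in one operation, and the absolute configuration comes from a catalyst.
- The precursor has no stereocentre and no medium ring.

**Fragments (3 ⇒ 2 ⇒ 1; 6 ⇒ 5 ⇒ 4).**
- **3** needs only a vinyl group in place of the bromine of ketal **2**, which is the protected form of commercial **1**.
- **6** is the silyl enol ether of diazo keto ester **5**, made by diazo transfer to **4**.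

## Alternatives that were turned down

**Alternative 1:** (the textbook route) cut at C8=C9 of a Δ8 precursor.
- *Forward:* ring-closing metathesis of diene **A1** to the trisubstituted cycloheptene diol **A2**, acylation at O6, then transposition of the alkene to the 8(14)-en-9-ol by epoxidation and base-induced opening, or by photooxygenation.
- *Why turned down:* **A1** already holds C1, C4, C5 and C6, that is the quaternary centre and the whole crowded cluster, which must be built linearly on a cyclopentane. The key step makes one bond and no stereocentre. The late transposition must pick C14 among three allylic positions (C7, C10, C14). It must also bring oxygen to C9 from the β face, the face shielded by the C15 methyl group. Two weak selectivities would sit at the end of the longest sequence.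

**Alternative 2:** cut at C5–C6 and C1–C10 through a cyclobutane that is cleaved afterwards (de Mayo logic), suggested by the 1,4-relationship of O6 and O9.
- *Forward:* [2+2] photocycloaddition of cyclopentenol **A3** with enol acetate **A4** to photoadduct **A5**, then retro-aldol fragmentation of its C6–C10 bond to the cycloheptane-1,4-dione **A6**.
- *Why turned down:* the more substituted alkene carbon C1 would have to bond to the α-carbon of the enone, opposite to the usual orientation. The enone would have to approach **A3** on the face that carries the isopropyl group. The cyclobutane forces H5 cis to C15, so C5 must be epimerised next to a β-hydroxy group that can leave by retro-aldol or elimination. Finally, the two ketones of **A6** must be told apart, and C14 still has to be added.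

**Alternative 3:** cut at C8–C9.
- *Forward:* intramolecular Nozaki–Hiyama–Kishi reaction of iodo aldehyde **A7**, which closes ring B and gives the 2-methylene carbinol directly.
- *Why turned down:* the step is attractive on paper, but **A7** contains four of the five stereocentres, including C1 next to C5 next to C4, so the precursor is hardly simpler than the product. The closure forms one bond. The configuration at C9 would be left to the conformation of a forming seven-membered ring, with no clear control element. The route to **A7** is as long and linear as that of Alternative 1.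

Key step: step 5

Assumption: Rh2(S-PTAD)4 is taken to give the (1R,2S)-cyclopropane **7**, the sense expected for this ligand family with monosubstituted alkenes. If the sense is opposite, the equally available Rh2(R-PTAD)4 is used and nothing else changes.

## Route

Step 1
Reactants: 1 2-bromo-3-methylcyclopent-2-en-1-one
Product: 2 6-bromo-7-methyl-1,4-dioxaspiro[4.4]non-6-ene
Conditions: HOCH2CH2OH (5 equiv), p-TsOH·H2O (cat.), benzene, reflux, Dean–Stark
Reagents that add atoms: ethylene glycol, OCCO
Why: Acid-catalysed ketalisation with azeotropic removal of water; the α-bromine holds the alkene in the tetrasubstituted C5=C1 position, as is known for 2-bromocycloalkenones. The ketal makes the later diene electron-rich, achiral and identical on both faces at C4.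

Step 2
Reactants: 2 6-bromo-7-methyl-1,4-dioxaspiro[4.4]non-6-ene
Product: 3 6-ethenyl-7-methyl-1,4-dioxaspiro[4.4]non-6-ene
Conditions: Bu3SnCH=CH2 (1.3 equiv), Pd(PPh3)4 (5 mol %), toluene, 100 °C
Reagents that add atoms: tributyl(vinyl)stannane, C=C[Sn](CCCC)(CCCC)CCCC
Why: Stille coupling of an alkenyl bromide under neutral conditions installs C6=C7 and leaves the allylic ketal untouched. No stereocentre is formed.

Step 3
Reactants: 4 methyl acetoacetate
Product: 5 methyl 2-diazo-3-oxobutanoate
Conditions: p-ABSA (1.1 equiv), Et3N, MeCN, 0 °C to rt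
Reagents that add atoms: 4-acetamidobenzenesulfonyl azide, CC(=O)Nc1ccc(cc1)S(=O)(=O)N=[N+]=[N-]
Why: Regitz diazo transfer to an active methylene compound, a standard preparation of this diazo keto ester.

Step 4
Reactants: 5 methyl 2-diazo-3-oxobutanoate
Product: 6 methyl 3-[(tert-butyldimethylsilyl)oxy]-2-diazobut-3-enoate
Conditions: TBSOTf (1.1 equiv), Et3N (1.3 equiv), CH2Cl2, 0 °C
Reagents that add atoms: tert-butyldimethylsilyl trifluoromethanesulfonate, CC(C)(C)[Si](C)(C)OS(=O)(=O)C(F)(F)F
Why: Soft enolisation and O-silylation of the acetyl group turn the acceptor/acceptor diazo compound into a donor/acceptor vinyldiazoacetate that carries C8, C9, C10, C14 and O9 of the target.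

Step 5
Reactants: 3 6-ethenyl-7-methyl-1,4-dioxaspiro[4.4]non-6-ene; 6 methyl 3-[(tert-butyldimethylsilyl)oxy]-2-diazobut-3-enoate
Product: 8 methyl (1R)-9-[(tert-butyldimethylsilyl)oxy]-4,4-(ethane-1,2-diylbisoxy)-11,12,13-trinordauca-5,8-dien-14-oate, via cis-divinylcyclopropane 7 (not isolated)
Conditions: Rh2(S-PTAD)4 (1 mol %), 6 (2 equiv, slow addition), hexanes, 0 °C to rt; then 60 °C
Reagents that add atoms: none
Why: The catalyst expels N2 from 6 to give a donor/acceptor vinylcarbenoid that cyclopropanates only the monosubstituted C6=C7 alkene of 3, forming C7–C8 and the temporary bond C6–C8 of 7; the tetrasubstituted C5=C1 alkene is too hindered for this bulky carbenoid, which secures the site selectivity. As is general for donor/acceptor carbenoids, the donor (siloxyvinyl) group ends up cis to the alkene substituent, so the two vinyl units of 7 are cis and can reach the endo boat transition state of a [3,3] shift that breaks C6–C8 and forms C1–C10. This is the tandem cyclopropanation/Cope rearrangement (formal [4+3] cycloaddition), which has close precedent with 2-methyl-1-vinylcycloalkenes and this same diazo ester. Ring B is closed by the sigmatropic step, a ring expansion of the three-membered ring in which the boat geometry makes both ring alkenes (C5=C6 and C8=C9) Z. C1 is the only stereocentre of 8: in the boat only one face of C1 can reach C10, so its configuration is relayed stereospecifically from C6 of 7, and C6 is fixed by the chiral carboxylate ligands during carbene transfer. Release of cyclopropane strain pays for making the quaternary centre against the methyl group that points into the boat, and gentle heating should complete the shift. A hydrocarbon solvent and slow addition favour attack at the carbenoid carbon over vinylogous attack and over carbene dimerisation.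

Step 6
Reactants: 8 methyl (1R)-9-[(tert-butyldimethylsilyl)oxy]-4,4-(ethane-1,2-diylbisoxy)-11,12,13-trinordauca-5,8-dien-14-oate
Product: 10 methyl (1R,5S,6S)-9-[(tert-butyldimethylsilyl)oxy]-4,4-(ethane-1,2-diylbisoxy)-6-hydroxy-11,12,13-trinordauc-8-en-14-oate, via C6-alkylborane 9 (not isolated)
Conditions: BH3·THF (2 equiv), THF, 0 °C to rt; then NaBO3·4H2O, THF/H2O, rt
Reagents that add atoms: borane–tetrahydrofuran (boron of 9 only), [BH3-][O+]1CCCC1; sodium perborate, [Na+].[Na+].O[B-]1(O)OO[B-](O)(O)OO1
Why: Hydroboration–oxidation puts boron on the less substituted C6 and hydrogen on C5 in a syn addition from the α face, opposite the pseudoaxial C15 methyl group on C1 (the facial bias known from Δ5-steroids with their angular methyl group), the ketal being the same on both faces; this sets 5α-H (trans fusion) and 6α-OH together. The tetrasubstituted push–pull alkene C8=C9 and the ester should be inert to BH3 at this temperature, and perborate avoids the strong base that would cleave the enol silane.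

Step 7
Reactants: 10 methyl (1R,5S,6S)-9-[(tert-butyldimethylsilyl)oxy]-4,4-(ethane-1,2-diylbisoxy)-6-hydroxy-11,12,13-trinordauc-8-en-14-oate
Product: 11 methyl (1R,5S,6S)-9-[(tert-butyldimethylsilyl)oxy]-6-hydroxy-4-oxo-11,12,13-trinordauc-8-en-14-oate
Conditions: PPTS (0.2 equiv), acetone/H2O (10:1), rt to 40 °C
Reagents that add atoms: water, O
Why: Mild acid hydrolysis of a ketal; cyclopentanone ketals open readily because the five-membered ring favours the sp2 carbon, whereas the electron-poor enol silane is protonated at carbon much more slowly. The weak acid should keep C5 from epimerising and the β-hydroxyl group from eliminating.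

Step 8
Reactants: 11 methyl (1R,5S,6S)-9-[(tert-butyldimethylsilyl)oxy]-6-hydroxy-4-oxo-11,12,13-trinordauc-8-en-14-oate
Product: 12 methyl (1R,4R,5S,6S)-9-[(tert-butyldimethylsilyl)oxy]-4,6-dihydroxydauc-8-en-14-oate
Conditions: i-PrMgCl (4 equiv), CeCl3 (4 equiv, dried), THF, −78 to −30 °C; aq. NH4Cl
Reagents that add atoms: isopropylmagnesium chloride, CC(C)[Mg]Cl
Why: Organocerium 1,2-addition; the low basicity suppresses enolisation, retro-aldol cleavage and β-hydride reduction, and the vinylogous-carbonate ester is far less electrophilic than the ketone. The nucleophile attacks C4 from the α face, anti to the C6 branch on neighbouring C5 and to the C15 methyl group, which gives the 4β-hydroxyl group (4R).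

Step 9
Reactants: 12 methyl (1R,4R,5S,6S)-9-[(tert-butyldimethylsilyl)oxy]-4,6-dihydroxydauc-8-en-14-oate
Product: 14 (1R,4R,5S,6S)-4,6-dihydroxydauc-8(14)-en-9-one, via allylic alcohol 13 (not isolated)
Conditions: i-Bu2AlH (5 equiv), CH2Cl2, −78 °C; then 1 M aq. HCl, THF, 0 °C to rt
Reagents that add atoms: none
Why: Hydride reduction of the enoate gives allylic alcohol 13; on acidification its hydroxyl group ionises with push from the enol silane, and loss of the silyl group from the silyloxocarbenium ion gives the α-methylene ketone (reduction–hydrolysis transposition of a vinylogous ester, Stork–Danheiser logic). Short contact with dilute acid should spare the tertiary alcohol and keep the alkene exocyclic; attack of O6 on C14 would be a disfavoured 5-endo-trig closure.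

Step 10
Reactants: 15 4-hydroxybenzoic acid
Product: 17 4-[(tert-butyldimethylsilyl)oxy]benzoic acid, via bis-silyl derivative 16 (not isolated)
Conditions: TBSCl (2.2 equiv), imidazole (4.5 equiv), DMF, rt; then AcOH/THF/H2O (3:1:1), rt
Reagents that add atoms: tert-butyldimethylsilyl chloride, CC(C)(C)[Si](C)(C)Cl
Why: Exhaustive silylation followed by selective hydrolysis of the much more labile silyl ester, a standard way to phenol-protected hydroxybenzoic acids.

Step 11
Reactants: 14 (1R,4R,5S,6S)-4,6-dihydroxydauc-8(14)-en-9-one; 17 4-[(tert-butyldimethylsilyl)oxy]benzoic acid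
Product: 18 (1R,4R,5S,6S)-4-hydroxy-9-oxodauc-8(14)-en-6-yl 4-[(tert-butyldimethylsilyl)oxy]benzoate
Conditions: DCC (1.5 equiv), DMAP (0.3 equiv), CH2Cl2, 0 °C to rt
Reagents that add atoms: none
Why: Steglich esterification; only the secondary O6 reacts, since the tertiary O4 next to the isopropyl group is inert and no O9 hydroxyl group exists yet. Any transannular O6/C9 hemiketal is in equilibrium with 14 and is drained by the acylation.

Step 12
Reactants: 18 (1R,4R,5S,6S)-4-hydroxy-9-oxodauc-8(14)-en-6-yl 4-[(tert-butyldimethylsilyl)oxy]benzoate
Product: 19 (1R,4R,5S,6S,9R)-4,9-dihydroxydauc-8(14)-en-6-yl 4-[(tert-butyldimethylsilyl)oxy]benzoate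
Conditions: NaBH4, CeCl3·7H2O, MeOH, −78 °C
Reagents that add atoms: none
Why: Luche reduction is 1,2-selective for the α-methylene ketone and leaves the ester and the aryl silyl ether alone. Hydride should come from the α face because the β face of C9 is shielded by the C15 methyl group in the 1,3-position, while the equatorial 6α-acyloxy group points away from the ring; this gives the 9β-hydroxyl group (9R).

Step 13
Reactants: 19 (1R,4R,5S,6S,9R)-4,9-dihydroxydauc-8(14)-en-6-yl 4-[(tert-butyldimethylsilyl)oxy]benzoate
Product: 20 (1R,4R,5S,6S,9R)-4,9-dihydroxydauc-8(14)-en-6-yl 4-hydroxybenzoate (target)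
Conditions: Bu4NF/AcOH (1:1, 1.2 equiv), THF, 0 °C
Reagents that add atoms: none
Why: Aryl silyl ethers are cleaved very fast by fluoride. The acetic acid buffer keeps the phenoxide and alkoxides from causing acyl migration or ester cleavage, and the allylic and tertiary alcohols are not touched.

## Compound list

1 | 2-bromo-3-methylcyclopent-2-en-1-one | CC1=C(Br)C(=O)CC1 | starting material
2 | 6-bromo-7-methyl-1,4-dioxaspiro[4.4]non-6-ene | BrC1=C(C)CCC12OCCO2 | intermediate
3 | 6-ethenyl-7-methyl-1,4-dioxaspiro[4.4]non-6-ene (achiral diene C7=C6–C5=C1) | C=CC1=C(C)CCC12OCCO2 | intermediate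
4 | methyl acetoacetate | COC(=O)CC(C)=O | starting material
5 | methyl 2-diazo-3-oxobutanoate | COC(=O)C(=[N+]=[N-])C(C)=O | intermediate
6 | methyl 3-[(tert-butyldimethylsilyl)oxy]-2-diazobut-3-enoate | COC(=O)C(=[N+]=[N-])C(=C)O[Si](C)(C)C(C)(C)C | intermediate
7 | methyl (1R,2S)-1-{1-[(tert-butyldimethylsilyl)oxy]ethenyl}-2-(7-methyl-1,4-dioxaspiro[4.4]non-6-en-6-yl)cyclopropane-1-carboxylate (siloxyvinyl and cyclopentenyl groups cis) | COC(=O)[C@]1(C(=C)O[Si](C)(C)C(C)(C)C)C[C@H]1C2=C(C)CCC23OCCO3 | intermediate
8 | methyl (1R)-9-[(tert-butyldimethylsilyl)oxy]-4,4-(ethane-1,2-diylbisoxy)-11,12,13-trinordauca-5,8-dien-14-oate (hydroazulene with C5=C6 and C8=C9, C4 ketal, C15 methyl on C1) | COC(=O)C1=C(O[Si](C)(C)C(C)(C)C)C[C@@]2(C)CCC3(OCCO3)C2=CC1 | intermediate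
9 | 6α-boryl, 5α-H adduct of 8 (monoalkylborane at C6) | COC(=O)C1=C(O[Si](C)(C)C(C)(C)C)C[C@@]2(C)CCC3(OCCO3)[C@@H]2[C@@H](B)C1 | intermediate
10 | methyl (1R,5S,6S)-9-[(tert-butyldimethylsilyl)oxy]-4,4-(ethane-1,2-diylbisoxy)-6-hydroxy-11,12,13-trinordauc-8-en-14-oate (trans-fused, 5α-H, 6α-OH) | COC(=O)C1=C(O[Si](C)(C)C(C)(C)C)C[C@@]2(C)CCC3(OCCO3)[C@@H]2[C@@H](O)C1 | intermediate
11 | methyl (1R,5S,6S)-9-[(tert-butyldimethylsilyl)oxy]-6-hydroxy-4-oxo-11,12,13-trinordauc-8-en-14-oate | COC(=O)C1=C(O[Si](C)(C)C(C)(C)C)C[C@@]2(C)CCC(=O)[C@@H]2[C@@H](O)C1 | intermediate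
12 | methyl (1R,4R,5S,6S)-9-[(tert-butyldimethylsilyl)oxy]-4,6-dihydroxydauc-8-en-14-oate (4β-OH, 4α-isopropyl) | COC(=O)C1=C(O[Si](C)(C)C(C)(C)C)C[C@@]2(C)CC[C@@](O)(C(C)C)[C@@H]2[C@@H](O)C1 | intermediate
13 | (1R,4R,5S,6S)-9-[(tert-butyldimethylsilyl)oxy]dauc-8-ene-4,6,14-triol | OCC1=C(O[Si](C)(C)C(C)(C)C)C[C@@]2(C)CC[C@@](O)(C(C)C)[C@@H]2[C@@H](O)C1 | intermediate
14 | (1R,4R,5S,6S)-4,6-dihydroxydauc-8(14)-en-9-one | C=C1C[C@H](O)[C@@H]2[C@](C)(CC[C@@]2(O)C(C)C)CC1=O | intermediate
15 | 4-hydroxybenzoic acid | OC(=O)c1ccc(O)cc1 | starting material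
16 | tert-butyldimethylsilyl 4-[(tert-butyldimethylsilyl)oxy]benzoate | CC(C)(C)[Si](C)(C)OC(=O)c1ccc(O[Si](C)(C)C(C)(C)C)cc1 | intermediate
17 | 4-[(tert-butyldimethylsilyl)oxy]benzoic acid | CC(C)(C)[Si](C)(C)Oc1ccc(cc1)C(=O)O | intermediate
18 | (1R,4R,5S,6S)-4-hydroxy-9-oxodauc-8(14)-en-6-yl 4-[(tert-butyldimethylsilyl)oxy]benzoate | C=C1C[C@H](OC(=O)c2ccc(O[Si](C)(C)C(C)(C)C)cc2)[C@@H]2[C@](C)(CC[C@@]2(O)C(C)C)CC1=O | intermediate
19 | (1R,4R,5S,6S,9R)-4,9-dihydroxydauc-8(14)-en-6-yl 4-[(tert-butyldimethylsilyl)oxy]benzoate | C=C1C[C@H](OC(=O)c2ccc(O[Si](C)(C)C(C)(C)C)cc2)[C@@H]2[C@](C)(CC[C@@]2(O)C(C)C)C[C@H]1O | intermediate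
20 | (1R,4R,5S,6S,9R)-4,9-dihydroxydauc-8(14)-en-6-yl 4-hydroxybenzoate | C=C1C[C@H](OC(=O)c2ccc(O)cc2)[C@@H]2[C@](C)(CC[C@@]2(O)C(C)C)C[C@H]1O | target

## Step count and least certain steps

Total step count: 13. Longest linear sequence: 10 steps (steps 1, 2, 5, 6, 7, 8, 9, 11, 12, 13).

**Step 5 (key step).**
- *Most likely problem:* slow or unselective carbene transfer. The vinyl group of **3** is flanked by the ketal and twisted out of conjugation, so vinylogous attack on the carbenoid, carbene dimerisation or loss of enantiocontrol can compete. The [3,3] shift may also lag, because the methyl group on C1 points into the boat.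
- *Fallback, from **3** and **5**, back at **7** and so **8**:* the two events are separated. The vinyl group of **3** is cyclopropanated with the acceptor/acceptor carbene from **5**, using a chiral cobalt amidoporphyrin [Co(Por*)] (divalent cobalt, metalloradical mechanism). This catalyst class is known for α-keto diazoacetates and places the ketone cis to the alkene substituent. The product is methyl (1R,2S)-1-acetyl-2-(7-methyl-1,4-dioxaspiro[4.4]non-6-en-6-yl)cyclopropane-1-carboxylate F1. Enol silylation of the acetyl group (TBSOTf, Et3N) then creates the second vinyl group, which is **7**, and this rearranges on warming.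

**Step 6.**
- *Most likely problem:* poor facial selectivity. The α face is the slightly concave face of the cyclohepta-1,4-diene, which works against the shielding of the β face by the C15 methyl group.
- *Fallback, from **8**, back at **11** (step 7 is skipped):* the allylic ketal of **8**, far more labile than a saturated one, is hydrolysed with PPTS in wet acetone to the cross-conjugated enone methyl (1R)-9-[(tert-butyldimethylsilyl)oxy]-4-oxo-11,12,13-trinordauca-5,8-dien-14-oate F2. Copper-catalysed conjugate borylation (CuCl, NaOt-Bu, a chiral Josiphos-type bisphosphine, B2pin2, MeOH, THF) puts boron on C6 under ligand control. Protonation of the enolate on the face away from C15 gives the 6α-pinacolboryl 5α-H ketone F3, and NaBO3 oxidation with retention gives **11**.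

**Step 7.**
- *Most likely problem:* competing loss of the enol silane, or acid-induced β-elimination of O6 and epimerisation at C5 once the ketone is free, because the product is a β-hydroxy ketone with an enolisable fusion carbon.
- *Fallback, from **10**, back at **14**:* O6 is masked first (TBSOTf, 2,6-lutidine) as the 6-O-TBS ether of 10 F4. The ketal is then removed by neutral exchange (I2 cat., acetone) to give the 6-O-TBS ether of 11 F5. Isopropylcerium addition gives the 6-O-TBS ether of 12 F6, and i-Bu2AlH gives the 6-O-TBS ether of 13 F7. Aqueous HF in MeCN removes both silyl groups and triggers the loss of the allylic hydroxyl group.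

**Step 8.**
- *Most likely problem:* enolisation, retro-aldol cleavage of the C6 alkoxide, or β-hydride reduction instead of addition. A secondary nucleophile has to attack a ketone next to the crowded C5.
- *Fallback, from **11**, back at **12**:* a smaller sp2 nucleophile without β-hydrogen is used (isopropenylmagnesium bromide, CeCl3, THF, −78 °C). It should add from the same α face to give the 4β-hydroxy-4α-isopropenyl compound methyl 9-[(tert-butyldimethylsilyl)oxy]-4,6-dihydroxydauca-8,11-dien-14-oate F8. Its 1,1-disubstituted alkene is then hydrogenated selectively with RhCl(PPh3)3 and H2.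

**Step 12.**
- *Most likely problem:* poor facial selectivity of a small hydride on a flexible cycloheptenone, so that attack from the β face competes.
- *Fallback, from **18**, back at **20**:* the reduction product of wrong configuration, the 9α-alcohol (9S epimer of 19) F9, is inverted by a Mitsunobu reaction (4-nitrobenzoic acid, PPh3, DIAD) to the 9β-(4-nitrobenzoate) F10. K2CO3 in MeOH at 0 °C then cleaves the activated nitrobenzoate and the aryl silyl ether together. The hindered C6 ester, further deactivated as its phenoxide, should survive.

## Further compounds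

F1 | step 5 | methyl (1R,2S)-1-acetyl-2-(7-methyl-1,4-dioxaspiro[4.4]non-6-en-6-yl)cyclopropane-1-carboxylate | COC(=O)[C@]1(C(C)=O)C[C@H]1C2=C(C)CCC23OCCO3
F2 | step 6 | methyl (1R)-9-[(tert-butyldimethylsilyl)oxy]-4-oxo-11,12,13-trinordauca-5,8-dien-14-oate | COC(=O)C1=C(O[Si](C)(C)C(C)(C)C)C[C@@]2(C)CCC(=O)C2=CC1
F3 | step 6 | methyl (1R)-9-[(tert-butyldimethylsilyl)oxy]-4-oxo-6α-(4,4,5,5-tetramethyl-1,3,2-dioxaborolan-2-yl)-5α-H-11,12,13-trinordauc-8-en-14-oate | COC(=O)C1=C(O[Si](C)(C)C(C)(C)C)C[C@@]2(C)CCC(=O)[C@@H]2[C@@H](B3OC(C)(C)C(C)(C)O3)C1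
F4 | step 7 | 6-O-(tert-butyldimethylsilyl) ether of 10 | COC(=O)C1=C(O[Si](C)(C)C(C)(C)C)C[C@@]2(C)CCC3(OCCO3)[C@@H]2[C@@H](O[Si](C)(C)C(C)(C)C)C1
F5 | step 7 | 6-O-(tert-butyldimethylsilyl) ether of 11 | COC(=O)C1=C(O[Si](C)(C)C(C)(C)C)C[C@@]2(C)CCC(=O)[C@@H]2[C@@H](O[Si](C)(C)C(C)(C)C)C1
F6 | step 7 | 6-O-(tert-butyldimethylsilyl) ether of 12 | COC(=O)C1=C(O[Si](C)(C)C(C)(C)C)C[C@@]2(C)CC[C@@](O)(C(C)C)[C@@H]2[C@@H](O[Si](C)(C)C(C)(C)C)C1
F7 | step 7 | 6-O-(tert-butyldimethylsilyl) ether of 13 | OCC1=C(O[Si](C)(C)C(C)(C)C)C[C@@]2(C)CC[C@@](O)(C(C)C)[C@@H]2[C@@H](O[Si](C)(C)C(C)(C)C)C1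
F8 | step 8 | methyl 9-[(tert-butyldimethylsilyl)oxy]-4β,6α-dihydroxydauca-8,11-dien-14-oate (4α-isopropenyl) | COC(=O)C1=C(O[Si](C)(C)C(C)(C)C)C[C@@]2(C)CC[C@@](O)(C(C)=C)[C@@H]2[C@@H](O)C1
F9 | step 12 | (1R,4R,5S,6S,9S)-4,9-dihydroxydauc-8(14)-en-6-yl 4-[(tert-butyldimethylsilyl)oxy]benzoate | C=C1C[C@H](OC(=O)c2ccc(O[Si](C)(C)C(C)(C)C)cc2)[C@@H]2[C@](C)(CC[C@@]2(O)C(C)C)C[C@@H]1O
F10 | step 12 | (1R,4R,5S,6S,9R)-4-hydroxy-9-[(4-nitrobenzoyl)oxy]dauc-8(14)-en-6-yl 4-[(tert-butyldimethylsilyl)oxy]benzoate | C=C1C[C@H](OC(=O)c2ccc(O[Si](C)(C)C(C)(C)C)cc2)[C@@H]2[C@](C)(CC[C@@]2(O)C(C)C)C[C@H]1OC(=O)c1ccc(cc1)[N+](=O)[O-]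
A1 | alternative 1 | (1R,2S,3R)-3-allyl-2-[(1S)-1-hydroxy-3-methylbut-3-enyl]-1-isopropyl-3-methylcyclopentan-1-ol (metathesis diene) | C=CC[C@@]1(C)CC[C@@](O)(C(C)C)[C@@H]1[C@@H](O)CC(C)=C
A2 | alternative 1 | (1R,4R,5S,6S)-dauc-8-ene-4,6-diol | CC1=CC[C@@]2(C)CC[C@@](O)(C(C)C)[C@@H]2[C@@H](O)C1
A3 | alternative 2 | (R)-1-isopropyl-3-methylcyclopent-2-en-1-ol | CC1=C[C@](O)(C(C)C)CC1
A4 | alternative 2 | 3-acetoxycyclopent-2-en-1-one | CC(=O)OC1=CC(=O)CC1
A5 | alternative 2 | cis-anti-cis 5-4-5 photoadduct (C6 acetoxy, C9 ketone, cyclobutane C1–C5–C6–C10, H5 cis to C15) | CC(=O)O[C@@]12CCC(=O)[C@@H]1[C@@]1(C)CC[C@@](O)(C(C)C)[C@@H]21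
A6 | alternative 2 | (1R,4R,5R)-4-hydroxy-14-nordaucane-6,9-dione (after epimerisation at C5) | O=C1CCC(=O)[C@@H]2[C@](C)(CC[C@@]2(O)C(C)C)C1
A7 | alternative 3 | iodo aldehyde: cyclopentane with C1 (methyl, CH2CHO), C4 (OH, isopropyl) and C5 bearing the (1S)-1-[(tert-butyldimethylsilyl)oxy]-3-iodobut-3-enyl chain | C=C(I)C[C@H](O[Si](C)(C)C(C)(C)C)[C@@H]1[C@@](C)(CC=O)CC[C@@]1(O)C(C)C
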